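**Compound numbers used throughout** (full names and SMILES are in the list after the steps): 1 and 5 are the two aryl aldehydes, 2–4 the propargylic alcohol series, 6 the allenylzinc reagent, 7–8 the homopropargylic alcohol and its silyl ether, 9–10 the acetylide and ynolate, 11 the siloxyalkyne, 12–16 the cyclobutenone branch, 17–20 the intermediates of the annulation, 21 its product, 22 the benzylic cation, 23–24 the protected dihydrobenzofurans, 25 the target.

## Analysis of the target

Target 25 is a 2,3-dihydrobenzofuran (O1, C2, C3, C3a–C7a). It carries a 4-hydroxy-3-methoxyphenyl ring on C2, a 3,5-dihydroxyphenyl ring on C3, a hydroxyl on C4 and an (E)-4-hydroxy-3-methoxystyryl group on C6. The only stereocentres are C2 and C3, both R, with the two aryl groups trans on the five-membered ring. The two centres are not equally demanding. C2 is a benzylic ether carbon para to a phenolic oxygen, so it can ionise and re-close and its configuration follows that of C3. C3 is an all-carbon methine that has to be set absolutely and then kept away from any E1 or base-induced loss of its proton. The sensitive groups are five free phenols (oxidation), an electron-rich E-stilbene (acid, hydrogenation), the acid-labile O1–C2 bond and two methyl ethers that must stay. The hard part is the benzo ring: the C3 side chain sits on C3a between two oxygens (O1 on C7a, OH on C4) and the styryl group on C6 is meta to both, a pattern that electrophilic substitution of a resorcinol does not give. This 2,5-dicarbon-substituted resorcinol is exactly what a vinylketene (supplying C7a, C5, C6, C7) and an oxygen-substituted alkyne (supplying C3a, C4) assemble, and the strategy rests on that.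

## Retrosynthetic reasoning

**25 to 24 to 23 (protecting groups).** The four phenols that take no part in ring construction travel as benzyl ethers, and the C4 oxygen as the triisopropylsilyl ether that the annulation delivers. Benzyl is removed last by a Lewis acid because hydrogenolysis would reduce the stilbene. The gain is stability towards organolithium and organozinc reagents and towards heat.

**23 to 21 (cut O1–C2).** C2 is the one centre that can be formed under thermodynamic control. A silyloxy group on a carbon para to an aryl ether oxygen ionises to cation 22, the neighbouring phenol closes the five-membered ring, and the aryl group on C3 dictates trans. Cutting C2–C3 or C3–C3a instead would mean creating C3 on a crowded, fully substituted ring. The forward reaction has to ionise C2 without touching the C3–H bond or the stilbene.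

**21 to 11 + 16 (key disconnection; cut C3a–C7a and C4–C5).** The benzo ring is taken apart into siloxyalkyne 11 and cyclobutenone 16. The substitution pattern then arises by construction, the two halves of the molecule are joined as the ring forms, and the two resorcinol oxygens emerge differentiated: one free (from the ketene carbonyl), one silylated. Forward, 16 must open to vinylketene 17 and be captured regiospecifically by 11, then pass through 18, 19 and 20 to 21.

**16 to 12 + 13, and 12 to 5.** The bond between the four-membered ring and the styryl group is cut. An alkenyllithium (14) adds to the vinylogous ester 13 and acid transposes the adduct 15 to the enone. Iodoalkene 12 comes from aldehyde 5 by a one-carbon iodo-olefination that fixes the E geometry.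

**11 to 8 to 7.** The C–O bond at the alkyne terminus is cut. The terminal alkyne 8 is deprotonated to 9, oxidised to ynolate 10 and silylated on oxygen. The carbinol of 7 is silylated beforehand, both to mask it against the ketene and to serve later as the leaving group.

**7 to 4 + 5 (cut C2–C3).** This bond joins the two benzylic carbons. Forming it by addition of the chiral allenylzinc 6 to aldehyde 5 brings in the guaiacyl ring and the C2 oxygen at the right oxidation level. It also creates C3 with the alkyne already attached, and relays the central chirality of 4 through the axial chirality of 6 to C3. The carbinol configuration is of no consequence, since it is erased on ring closure.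

**4 to 3 to 2 to 1.** The mesylate comes from the propargylic alcohol, and that from catalytic asymmetric alkynylation of aldehyde 1 followed by removal of the alkynyl silyl group. This is the only step in which absolute configuration is introduced.

## Alternatives that were turned down

**Alternative 1: aryne insertion into a mandelate ester.** The disconnection cuts O1–C7a and C3–C3a. Forward, a fluoride source releases the aryne from silyl triflate A2. The alkoxide of mandelate A3 adds at the aryne carbon meta to the benzyloxy group, and the resulting aryl anion attacks the ester to give benzofuranone A1.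
- For it: the core is reached in one convergent step, the alkoxy group controls the aryne regiochemistry, and the bromide at C6 allows a late Heck reaction for the stilbene. On step economy to the bicyclic core it is stronger than the chosen route.
- Against it: A1 is racemic and has no C3 substituent. Adding the resorcinol aryl group to the C3 ketone gives a tertiary benzylic alcohol next to C2–H, which dehydrates to the aromatic 2,3-diarylbenzofuran and destroys both centres. Reducing that tetrasubstituted double bond enantioselectively would give the cis isomer, by a reaction with no secure footing for this substrate class.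
- In its place the chosen strategy offers C3 set absolutely before the ring exists, with C2 then following from it.

**Alternative 2: dione, aldehyde and sulfonium ylide annulation.** The disconnection cuts C3a–C3, C3–C2 and C2–O1. Forward, dione A5 condenses with aldehyde 1, the ylide from the chiral sulfonium salt A6 (or its antipode) adds to the alkylidene dione, and the enolate oxygen displaces the sulfide to give A4.
- For it: three bonds and both stereocentres, trans, from cheap materials in one operation. On stereochemical economy it is stronger than the chosen route.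
- Against it: the chiral information sits on the ylide carbon, which becomes C2, the centre that the target can re-equilibrate anyway. It has to be relayed to C3 through the facial selectivity of a Michael addition, which is less dependable. The carbocycle of A4 must then be dehydrogenated to a phenol in the presence of two benzylic C–H bonds whose loss would aromatise the furan ring, and the ester must be converted into the styryl group in about three further steps.
- The chosen route delivers the benzo ring at the aromatic oxidation level with the styryl group already in place.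

**Alternative 3: oxidative closure of a triarylethane.** The disconnection cuts O1–C2 at the C–H oxidation level. Forward, a mild oxidant converts the 4-hydroxybenzyl methylene of A8 into a quinone methide-type electrophile, and either ortho hydroxyl of the symmetrical resorcinol ring adds to give A7, one debenzylation from 25.
- For it: no C2 oxygen has to be installed, protected and ionised, the nucleophile is symmetrical, and the closure is not acidic. On redox and protecting-group economy it is stronger.
- Against it: the oxidised intermediate has a doubly benzylic hydrogen on C3 and can tautomerise to the triarylethene, erasing the only controlled stereocentre. Three free phenols and an electron-rich stilbene are exposed to the oxidant. A8 still needs the same tetrasubstituted benzo ring and the same C3 centre, so the central problem is only postponed.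
- The chosen route brings C2 in as a carbinol by the same C–C bond formation that sets C3, and needs no oxidant near free phenols.

Key step: step 9

Assumption: in step 1 the catalyst from Me2Zn and (R,R)-ProPhenol is taken to deliver the alkynyl group to the re face of 1; if Mosher ester analysis of 2 shows the opposite sense, the (S,S) ligand is used and nothing else changes.

## Route

Step 1
Reactants: 1 3,5-bis(benzyloxy)benzaldehyde
Product: 2 (S)-1-[3,5-bis(benzyloxy)phenyl]-3-(trimethylsilyl)prop-2-yn-1-ol
Conditions: ethynyltrimethylsilane, Me2Zn, (R,R)-ProPhenol (10 mol %), Ph3P=O (20 mol %), toluene, 0 °C; aq. NH4Cl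
Reagents that add atoms: ethynyltrimethylsilane, C#C[Si](C)(C)C
Why: Catalytic asymmetric alkynylation of an aryl aldehyde by the zinc alkynylide held in the chiral ligand pocket; re-face delivery sets the carbinol centre as S, the only source of absolute configuration in the route.

Step 2
Reactants: 2 (S)-1-[3,5-bis(benzyloxy)phenyl]-3-(trimethylsilyl)prop-2-yn-1-ol
Product: 3 (R)-1-[3,5-bis(benzyloxy)phenyl]prop-2-yn-1-ol
Conditions: K2CO3 (cat.), MeOH, 0 °C to rt
Reagents that add atoms: none
Why: Base-catalysed methanolysis of the alkynyl C–Si bond (protodesilylation), done here because the only stereocentre is a carbinol that mild base cannot epimerise; the descriptor changes from S to R only because ethynyl ranks below aryl.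

Step 3
Reactants: 3 (R)-1-[3,5-bis(benzyloxy)phenyl]prop-2-yn-1-ol
Product: 4 (R)-1-[3,5-bis(benzyloxy)phenyl]prop-2-yn-1-yl methanesulfonate
Conditions: MsCl, Et3N, CH2Cl2, −78 °C; used at once without purification
Reagents that add atoms: methanesulfonyl chloride, CS(=O)(=O)Cl
Why: O-Sulfonylation with retention at carbon; the two meta benzyloxy groups do not stabilise a benzylic cation, so the mesylate should survive cold handling until the next step.

Step 4
Reactants: 4 (R)-1-[3,5-bis(benzyloxy)phenyl]prop-2-yn-1-yl methanesulfonate; 5 4-(benzyloxy)-3-methoxybenzaldehyde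
Product: 7 (1R,2S)-2-[3,5-bis(benzyloxy)phenyl]-1-[4-(benzyloxy)-3-methoxyphenyl]but-3-yn-1-ol, via allenylzinc reagent 6 (not isolated)
Conditions: Pd(OAc)2 (5 mol %), PPh3 (5 mol %), Et2Zn (3 equiv), THF, −78 to −20 °C; aq. NH4Cl
Reagents that add atoms: none
Why: Marshall allenylzinc addition: zerovalent palladium displaces the mesylate anti (SN2'), transmetalation with Et2Zn gives the (M)-allenylzinc 6 with retention, and 6 adds to 5 through a cyclic SE2' transition state on the zinc-bearing face, so that C2 of 7 is formed with overall inversion relative to 4 and the carbinol C1 anti to it. The anti preference with an aryl aldehyde may be modest, which is tolerable because C1 is re-set in step 10.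

Step 5
Reactants: 7 (1R,2S)-2-[3,5-bis(benzyloxy)phenyl]-1-[4-(benzyloxy)-3-methoxyphenyl]but-3-yn-1-ol
Product: 8 tert-butyl{[(1R,2S)-2-[3,5-bis(benzyloxy)phenyl]-1-[4-(benzyloxy)-3-methoxyphenyl]but-3-yn-1-yl]oxy}dimethylsilane
Conditions: TBSOTf, 2,6-lutidine, CH2Cl2, −78 to 0 °C
Reagents that add atoms: tert-butyldimethylsilyl trifluoromethanesulfonate, CC(C)(C)[Si](C)(C)OS(=O)(=O)C(F)(F)F
Why: Silylation of the hindered secondary alcohol with a silyl triflate and a non-nucleophilic base; the ether masks the hydroxyl against the ketene of step 9 and remains an ionisable leaving group for step 10.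

Step 6
Reactants: 8 tert-butyl{[(1R,2S)-2-[3,5-bis(benzyloxy)phenyl]-1-[4-(benzyloxy)-3-methoxyphenyl]but-3-yn-1-yl]oxy}dimethylsilane
Product: 11 {[(3R,4R)-3-[3,5-bis(benzyloxy)phenyl]-4-[4-(benzyloxy)-3-methoxyphenyl]-4-[(tert-butyldimethylsilyl)oxy]but-1-yn-1-yl]oxy}tri(propan-2-yl)silane, via lithium acetylide 9 (not isolated), via lithium ynolate 10 (not isolated)
Conditions: n-BuLi (1.0 equiv), THF, −78 °C; LiOO-t-Bu (from t-BuOOH and LiN(SiMe3)2), −78 to 0 °C; TIPSOTf, −78 to 0 °C
Reagents that add atoms: lithium tert-butyl peroxide, [Li+].CC(C)(C)O[O-]; triisopropylsilyl trifluoromethanesulfonate, CC(C)[Si](C(C)C)(C(C)C)OS(=O)(=O)C(F)(F)F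
Why: Acetylide-to-ynolate oxidation: the acetylide attacks the electrophilic peroxide oxygen and expels tert-butoxide, and the bulky silyl triflate traps the ynolate on oxygen. One equivalent of base removes only the terminal alkyne proton, so the benzylic propargylic C–H and its stereocentre should be untouched.

Step 7
Reactants: 5 4-(benzyloxy)-3-methoxybenzaldehyde
Product: 12 (E)-1-(benzyloxy)-4-(2-iodoethenyl)-2-methoxybenzene
Conditions: CHI3, CrCl2, THF, 0 °C
Reagents that add atoms: iodoform, IC(I)I
Why: Takai olefination; the iodo-carbenoid generated from CHI3 and CrCl2 adds to the aldehyde and elimination from the less crowded adduct gives the E iodoalkene, as is usual for aryl aldehydes.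

Step 8
Reactants: 12 (E)-1-(benzyloxy)-4-(2-iodoethenyl)-2-methoxybenzene; 13 3-ethoxycyclobut-2-en-1-one
Product: 16 3-{(E)-2-[4-(benzyloxy)-3-methoxyphenyl]ethenyl}cyclobut-2-en-1-one, via alkenyllithium 14 (not isolated), via lithium alkoxide adduct 15 (not isolated)
Conditions: t-BuLi (2.1 equiv), Et2O, −78 °C; 13, −78 °C; 1 M HCl, 0 °C
Reagents that add atoms: none
Why: Iodine–lithium exchange retains the E geometry, 1,2-addition to the vinylogous ester gives 15, and acid hydrolysis of the enol ether with loss of the tertiary hydroxyl (Stork–Danheiser-type transposition) delivers the 3-substituted cyclobutenone.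

Step 9
Reactants: 11 {[(3R,4R)-3-[3,5-bis(benzyloxy)phenyl]-4-[4-(benzyloxy)-3-methoxyphenyl]-4-[(tert-butyldimethylsilyl)oxy]but-1-yn-1-yl]oxy}tri(propan-2-yl)silane; 16 3-{(E)-2-[4-(benzyloxy)-3-methoxyphenyl]ethenyl}cyclobut-2-en-1-one
Product: 21 2-{(1R,2R)-1-[3,5-bis(benzyloxy)phenyl]-2-[4-(benzyloxy)-3-methoxyphenyl]-2-[(tert-butyldimethylsilyl)oxy]ethyl}-5-{(E)-2-[4-(benzyloxy)-3-methoxyphenyl]ethenyl}-3-[(triisopropylsilyl)oxy]phenol, via vinylketene 17 (not isolated), via cyclobutenone adduct 18 (not isolated), via dienylketene 19 (not isolated), via cyclohexadienone 20 (not isolated)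
Conditions: 16 (1.3 equiv), toluene, 80 °C, then 110 °C
Reagents that add atoms: none
Why: Danheiser benzannulation, the known reaction of cyclobutenones with trialkylsiloxyalkynes that gives resorcinol monosilyl ethers, is the closest precedent and is used unchanged. Heat opens 16 reversibly by 4π electrocyclic cleavage to vinylketene 17, which stays at a low stationary concentration. The ynol ether 11 adds across the ketene C=C in a regiospecific (2+2) cycloaddition, its nucleophilic carbon (remote from oxygen, bearing the side chain) bonding to the ketene carbonyl carbon (C3a–C7a) and the siloxy carbon to the ketene α-carbon (C4–C5), to give 18. 4π opening of 18 gives dienylketene 19, and a 6π electrocyclisation between the ketene carbon and the terminal methylene (C7–C7a, the bond cleaved in 16) closes the benzo ring as cyclohexadienone 20, which tautomerises to phenol 21. No stereocentre is formed: the ring carbon that is stereogenic in 18 is planarised on ring opening, and the side-chain centres are spectators that only need to withstand neutral heating. The step needs regioselectivity, which the polarisation of the siloxyalkyne towards the ketene carbonyl secures, so that the chain ends on the carbon between the two oxygens and the styryl group para to it. It also needs chemoselectivity for the alkyne over the stilbene double bond, which follows from the far higher nucleophilicity of the ynol ether, and the bulky triisopropylsilyl group keeps silicon on oxygen so that the ketene-derived hydroxyl is the only free phenol.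

Step 10
Reactants: 21 2-{(1R,2R)-1-[3,5-bis(benzyloxy)phenyl]-2-[4-(benzyloxy)-3-methoxyphenyl]-2-[(tert-butyldimethylsilyl)oxy]ethyl}-5-{(E)-2-[4-(benzyloxy)-3-methoxyphenyl]ethenyl}-3-[(triisopropylsilyl)oxy]phenol
Product: 23 {[(2R,3R)-2-[4-(benzyloxy)-3-methoxyphenyl]-6-{(E)-2-[4-(benzyloxy)-3-methoxyphenyl]ethenyl}-3-[3,5-bis(benzyloxy)phenyl]-2,3-dihydro-1-benzofuran-4-yl]oxy}tri(propan-2-yl)silane, via benzylic cation 22 (not isolated)
Conditions: TsOH·H2O (0.2 equiv), CH2Cl2, 0 °C
Reagents that add atoms: none
Why: Acid-mediated SN1 etherification: the 4-alkoxyphenyl group lets the silyloxy group leave as silanol, and the free phenol captures the planar cation 22 in a 5-exo closure. The aryl group on C3 steers the C2 aryl group to the opposite face, and because closure is reversible under acid the trans (2R,3R) isomer should prevail whatever the carbinol configuration of 21; low temperature and catalytic acid are meant to keep the cation from losing the C3 proton and the stilbene from being protonated.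

Step 11
Reactants: 23 {[(2R,3R)-2-[4-(benzyloxy)-3-methoxyphenyl]-6-{(E)-2-[4-(benzyloxy)-3-methoxyphenyl]ethenyl}-3-[3,5-bis(benzyloxy)phenyl]-2,3-dihydro-1-benzofuran-4-yl]oxy}tri(propan-2-yl)silane
Product: 24 (2R,3R)-2-[4-(benzyloxy)-3-methoxyphenyl]-6-{(E)-2-[4-(benzyloxy)-3-methoxyphenyl]ethenyl}-3-[3,5-bis(benzyloxy)phenyl]-2,3-dihydro-1-benzofuran-4-ol
Conditions: Bu4NF, AcOH, THF, 0 °C
Reagents that add atoms: none
Why: Fluoride-induced cleavage of the aryl O–Si bond; buffering with acetic acid protonates the phenoxide as it forms, and benzyl ethers, the stilbene and the cyclic benzylic ether are inert to these conditions.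

Step 12
Reactants: 24 (2R,3R)-2-[4-(benzyloxy)-3-methoxyphenyl]-6-{(E)-2-[4-(benzyloxy)-3-methoxyphenyl]ethenyl}-3-[3,5-bis(benzyloxy)phenyl]-2,3-dihydro-1-benzofuran-4-ol
Product: 25 5-[(2R,3R)-4-hydroxy-2-(4-hydroxy-3-methoxyphenyl)-6-[(E)-2-(4-hydroxy-3-methoxyphenyl)ethenyl]-2,3-dihydro-1-benzofuran-3-yl]benzene-1,3-diol
Conditions: BCl3, pentamethylbenzene, CH2Cl2, −78 °C; MeOH quench
Reagents that add atoms: none
Why: Lewis-acid debenzylation with a non-basic cation scavenger; at −78 °C BCl3 cleaves aryl benzyl ethers but not aryl methyl ethers, and hydrogenolysis is excluded by the stilbene double bond. Pentamethylbenzene takes up the benzyl cations so that the electron-rich rings are not C-benzylated, and any reversible opening of O1–C2 returns the trans isomer.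

## Compound list

1 | 3,5-bis(benzyloxy)benzaldehyde | O=Cc1cc(OCc2ccccc2)cc(OCc2ccccc2)c1 | starting material
2 | (S)-1-[3,5-bis(benzyloxy)phenyl]-3-(trimethylsilyl)prop-2-yn-1-ol | C[Si](C)(C)C#C[C@H](c1cc(OCc2ccccc2)cc(OCc2ccccc2)c1)O | intermediate
3 | (R)-1-[3,5-bis(benzyloxy)phenyl]prop-2-yn-1-ol | C#C[C@H](c1cc(OCc2ccccc2)cc(OCc2ccccc2)c1)O | intermediate
4 | (R)-1-[3,5-bis(benzyloxy)phenyl]prop-2-yn-1-yl methanesulfonate | C#C[C@H](c1cc(OCc2ccccc2)cc(OCc2ccccc2)c1)OS(C)(=O)=O | intermediate
5 | 4-(benzyloxy)-3-methoxybenzaldehyde | O=Cc1ccc(OCc2ccccc2)c(OC)c1 | starting material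
6 | (M)-{3-[3,5-bis(benzyloxy)phenyl]propa-1,2-dien-1-yl}(ethyl)zinc, not isolated | [H]C([Zn]CC)=[C@@]=C([H])c1cc(OCc2ccccc2)cc(OCc2ccccc2)c1 | intermediate
7 | (1R,2S)-2-[3,5-bis(benzyloxy)phenyl]-1-[4-(benzyloxy)-3-methoxyphenyl]but-3-yn-1-ol (anti) | C#C[C@@H](c1cc(OCc2ccccc2)cc(OCc2ccccc2)c1)[C@@H](O)c1ccc(OCc2ccccc2)c(OC)c1 | intermediate
8 | tert-butyl{[(1R,2S)-2-[3,5-bis(benzyloxy)phenyl]-1-[4-(benzyloxy)-3-methoxyphenyl]but-3-yn-1-yl]oxy}dimethylsilane | C#C[C@@H](c1cc(OCc2ccccc2)cc(OCc2ccccc2)c1)[C@@H](O[Si](C)(C)C(C)(C)C)c1ccc(OCc2ccccc2)c(OC)c1 | intermediate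
9 | lithium acetylide of 8 (terminal C–H replaced by C–Li, stereocentres as in 8), not isolated | [Li]C#C[C@@H](c1cc(OCc2ccccc2)cc(OCc2ccccc2)c1)[C@@H](O[Si](C)(C)C(C)(C)C)c1ccc(OCc2ccccc2)c(OC)c1 | intermediate
10 | lithium (3R,4R)-3-[3,5-bis(benzyloxy)phenyl]-4-[4-(benzyloxy)-3-methoxyphenyl]-4-[(tert-butyldimethylsilyl)oxy]but-1-yn-1-olate, not isolated | [Li]OC#C[C@@H](c1cc(OCc2ccccc2)cc(OCc2ccccc2)c1)[C@@H](O[Si](C)(C)C(C)(C)C)c1ccc(OCc2ccccc2)c(OC)c1 | intermediate
11 | {[(3R,4R)-3-[3,5-bis(benzyloxy)phenyl]-4-[4-(benzyloxy)-3-methoxyphenyl]-4-[(tert-butyldimethylsilyl)oxy]but-1-yn-1-yl]oxy}tri(propan-2-yl)silane | CC(C)[Si](C(C)C)(C(C)C)OC#C[C@@H](c1cc(OCc2ccccc2)cc(OCc2ccccc2)c1)[C@@H](O[Si](C)(C)C(C)(C)C)c1ccc(OCc2ccccc2)c(OC)c1 | intermediate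
12 | (E)-1-(benzyloxy)-4-(2-iodoethenyl)-2-methoxybenzene | I/C=C/c1ccc(OCc2ccccc2)c(OC)c1 | intermediate
13 | 3-ethoxycyclobut-2-en-1-one | CCOC1=CC(=O)C1 | starting material
14 | (E)-2-[4-(benzyloxy)-3-methoxyphenyl]ethenyllithium, not isolated | [Li]/C=C/c1ccc(OCc2ccccc2)c(OC)c1 | intermediate
15 | lithium 1-{(E)-2-[4-(benzyloxy)-3-methoxyphenyl]ethenyl}-3-ethoxycyclobut-2-en-1-olate (racemic), not isolated | CCOC1=CC(O[Li])(/C=C/c2ccc(OCc3ccccc3)c(OC)c2)C1 | intermediate
16 | 3-{(E)-2-[4-(benzyloxy)-3-methoxyphenyl]ethenyl}cyclobut-2-en-1-one | O=C1C=C(/C=C/c2ccc(OCc3ccccc3)c(OC)c2)C1 | intermediate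
17 | (4E)-5-[4-(benzyloxy)-3-methoxyphenyl]-3-methylidenepenta-1,4-dien-1-one (vinylketene), not isolated | O=C=CC(=C)/C=C/c1ccc(OCc2ccccc2)c(OC)c1 | intermediate
18 | 4-{(3E)-4-[4-(benzyloxy)-3-methoxyphenyl]buta-1,3-dien-2-yl}-2-(side chain of 11)-3-[(triisopropylsilyl)oxy]cyclobut-2-en-1-one, both epimers at ring C4, not isolated | O=C1C([C@@H](c2cc(OCc3ccccc3)cc(OCc3ccccc3)c2)[C@@H](O[Si](C)(C)C(C)(C)C)c2ccc(OCc3ccccc3)c(OC)c2)=C(O[Si](C(C)C)(C(C)C)C(C)C)C1C(=C)/C=C/c1ccc(OCc2ccccc2)c(OC)c1 | intermediate
19 | dienylketene from ring opening of 18 (ketene and methylidene units cis across the siloxy-substituted double bond), not isolated | O=C=C([C@@H](c1cc(OCc2ccccc2)cc(OCc2ccccc2)c1)[C@@H](O[Si](C)(C)C(C)(C)C)c1ccc(OCc2ccccc2)c(OC)c1)/C(O[Si](C(C)C)(C(C)C)C(C)C)=C\C(=C)/C=C/c1ccc(OCc2ccccc2)c(OC)c1 | intermediate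
20 | 2-(side chain of 11)-5-{(E)-2-[4-(benzyloxy)-3-methoxyphenyl]ethenyl}-3-[(triisopropylsilyl)oxy]cyclohexa-2,4-dien-1-one, not isolated | O=C1CC(/C=C/c2ccc(OCc3ccccc3)c(OC)c2)=CC(O[Si](C(C)C)(C(C)C)C(C)C)=C1[C@@H](c1cc(OCc2ccccc2)cc(OCc2ccccc2)c1)[C@@H](O[Si](C)(C)C(C)(C)C)c1ccc(OCc2ccccc2)c(OC)c1 | intermediate
21 | 2-{(1R,2R)-1-[3,5-bis(benzyloxy)phenyl]-2-[4-(benzyloxy)-3-methoxyphenyl]-2-[(tert-butyldimethylsilyl)oxy]ethyl}-5-{(E)-2-[4-(benzyloxy)-3-methoxyphenyl]ethenyl}-3-[(triisopropylsilyl)oxy]phenol | Oc1cc(/C=C/c2ccc(OCc3ccccc3)c(OC)c2)cc(O[Si](C(C)C)(C(C)C)C(C)C)c1[C@@H](c1cc(OCc2ccccc2)cc(OCc2ccccc2)c1)[C@@H](O[Si](C)(C)C(C)(C)C)c1ccc(OCc2ccccc2)c(OC)c1 | intermediate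
22 | benzylic cation from 21 (silyloxy group lost from the carbinol carbon, C3 unchanged), not isolated | Oc1cc(/C=C/c2ccc(OCc3ccccc3)c(OC)c2)cc(O[Si](C(C)C)(C(C)C)C(C)C)c1[C@@H](c1cc(OCc2ccccc2)cc(OCc2ccccc2)c1)[CH+]c1ccc(OCc2ccccc2)c(OC)c1 | intermediate
23 | {[(2R,3R)-2-[4-(benzyloxy)-3-methoxyphenyl]-6-{(E)-2-[4-(benzyloxy)-3-methoxyphenyl]ethenyl}-3-[3,5-bis(benzyloxy)phenyl]-2,3-dihydro-1-benzofuran-4-yl]oxy}tri(propan-2-yl)silane | COc1cc(/C=C/c2cc(O[Si](C(C)C)(C(C)C)C(C)C)c3c(c2)O[C@@H](c2ccc(OCc4ccccc4)c(OC)c2)[C@@H]3c2cc(OCc4ccccc4)cc(OCc4ccccc4)c2)ccc1OCc1ccccc1 | intermediate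
24 | (2R,3R)-2-[4-(benzyloxy)-3-methoxyphenyl]-6-{(E)-2-[4-(benzyloxy)-3-methoxyphenyl]ethenyl}-3-[3,5-bis(benzyloxy)phenyl]-2,3-dihydro-1-benzofuran-4-ol | COc1cc(/C=C/c2cc(O)c3c(c2)O[C@@H](c2ccc(OCc4ccccc4)c(OC)c2)[C@@H]3c2cc(OCc4ccccc4)cc(OCc4ccccc4)c2)ccc1OCc1ccccc1 | intermediate
25 | 5-[(2R,3R)-4-hydroxy-2-(4-hydroxy-3-methoxyphenyl)-6-[(E)-2-(4-hydroxy-3-methoxyphenyl)ethenyl]-2,3-dihydro-1-benzofuran-3-yl]benzene-1,3-diol | COc1cc(/C=C/c2cc(O)c3c(c2)O[C@@H](c2ccc(O)c(OC)c2)[C@@H]3c2cc(O)cc(O)c2)ccc1O | target

## Step count and least certain steps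

Total: 12 steps. Longest linear sequence: 10 steps (steps 1–6 and 9–12, from aldehyde 1); the cyclobutenone branch (steps 7 and 8) is two steps from aldehyde 5.

**Step 9 (key step).** The most likely failure is that the strained dienone 16 and its ring-opened ketene 17, which carry an extra conjugated styryl unit, are consumed by self-reaction (ketene dimerisation, Diels–Alder-type oligomerisation) before the bimolecular (2+2) capture occurs. That capture is slowed by the branched, secondary substituent on the nucleophilic carbon of 11.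

Fallback, setting out from 11 and coming back at 23: the stilbene is attached after the annulation.
- Dichloroketene, made from trichloroacetyl chloride and Zn–Cu couple, is added to 3,3-diethoxyprop-1-yne to give 4,4-dichloro-3-(diethoxymethyl)cyclobut-2-en-1-one F1.
- Zn in AcOH/TMEDA removes both chlorines to give 3-(diethoxymethyl)cyclobut-2-en-1-one F2, a cyclobutenone without extra unsaturation.
- Heating F2 with 11 should give the acetal-bearing resorcinol monosilyl ether F3.
- TsOH·H2O in wet CH2Cl2 then closes the dihydrofuran as in step 10 and hydrolyses the acetal, giving the benzofuran-6-carbaldehyde F4.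
- Horner–Wadsworth–Emmons olefination of F4 with the potassium anion (KO-t-Bu, THF) of diethyl [4-(benzyloxy)-3-methoxybenzyl]phosphonate F5 installs the E-stilbene and gives 23. F5 is made by Arbuzov reaction of 4-(benzyloxy)-3-methoxybenzyl chloride with triethyl phosphite.

**Step 4.** The most likely failure is erosion of enantiomeric purity at C3. The aryl group stabilises the propargyl/allenyl metal species, so equilibration of the allenylpalladium and allenylzinc intermediates, or ionisation of the benzylic propargylic mesylate before oxidative addition, can scramble the axial chirality of 6.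

Fallback, setting out from 2 and coming back at 7:
- Methyl chloroformate and pyridine convert 2 into (S)-1-[3,5-bis(benzyloxy)phenyl]-3-(trimethylsilyl)prop-2-yn-1-yl methyl carbonate F6.
- Borylation with bis(pinacolato)diboron, catalysed by CuCl/NaO-t-Bu/Xantphos, proceeds by anti SN2' substitution and gives the isolable, configurationally stable (P)-allenylboronate F7.
- Heating F7 with 5 in toluene adds it through a closed six-membered transition state on the boron-bearing face. After work-up this gives (1R,2R)-2-[3,5-bis(benzyloxy)phenyl]-1-[4-(benzyloxy)-3-methoxyphenyl]-4-(trimethylsilyl)but-3-yn-1-ol F8, with the same sense at the propargylic carbon as in the zinc route.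
- K2CO3 in MeOH removes the alkynyl silyl group and gives 7.

**Step 1.** The most likely failure is insufficient enantioselectivity, through uncatalysed background addition of the small silylacetylide to the aryl aldehyde, or an unexpected sense of induction.

Fallback, setting out from 1 and coming back at 3:
- Ethynylmagnesium bromide adds to 1 to give racemic 1-[3,5-bis(benzyloxy)phenyl]prop-2-yn-1-ol F9.
- Novozym 435 (immobilised Candida antarctica lipase B) and vinyl acetate acylate the R enantiomer (aryl as the large, ethynyl as the medium substituent). This gives (R)-1-[3,5-bis(benzyloxy)phenyl]prop-2-yn-1-yl acetate F10 and leaves (S)-1-[3,5-bis(benzyloxy)phenyl]prop-2-yn-1-ol F11, which is separated.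
- Methanolysis of F10 with K2CO3 in MeOH gives 3.

## Further compounds

F1 | step 9 | 4,4-dichloro-3-(diethoxymethyl)cyclobut-2-en-1-one | O=C1C=C(C(OCC)OCC)C1(Cl)Cl
F2 | step 9 | 3-(diethoxymethyl)cyclobut-2-en-1-one | O=C1C=C(C(OCC)OCC)C1
F3 | step 9 | 2-{(1R,2R)-1-[3,5-bis(benzyloxy)phenyl]-2-[4-(benzyloxy)-3-methoxyphenyl]-2-[(tert-butyldimethylsilyl)oxy]ethyl}-5-(diethoxymethyl)-3-[(triisopropylsilyl)oxy]phenol | Oc1cc(C(OCC)OCC)cc(O[Si](C(C)C)(C(C)C)C(C)C)c1[C@@H](c1cc(OCc2ccccc2)cc(OCc2ccccc2)c1)[C@@H](O[Si](C)(C)C(C)(C)C)c1ccc(OCc2ccccc2)c(OC)c1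
F4 | step 9 | (2R,3R)-2-[4-(benzyloxy)-3-methoxyphenyl]-3-[3,5-bis(benzyloxy)phenyl]-4-[(triisopropylsilyl)oxy]-2,3-dihydro-1-benzofuran-6-carbaldehyde | O=Cc1cc(O[Si](C(C)C)(C(C)C)C(C)C)c2c(c1)O[C@@H](c1ccc(OCc3ccccc3)c(OC)c1)[C@@H]2c1cc(OCc2ccccc2)cc(OCc2ccccc2)c1
F5 | step 9 | diethyl [4-(benzyloxy)-3-methoxybenzyl]phosphonate | CCOP(=O)(Cc1ccc(OCc2ccccc2)c(OC)c1)OCC
F6 | step 4 | (S)-1-[3,5-bis(benzyloxy)phenyl]-3-(trimethylsilyl)prop-2-yn-1-yl methyl carbonate | C[Si](C)(C)C#C[C@H](c1cc(OCc2ccccc2)cc(OCc2ccccc2)c1)OC(=O)OC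
F7 | step 4 | (P)-{3-[3,5-bis(benzyloxy)phenyl]-1-(4,4,5,5-tetramethyl-1,3,2-dioxaborolan-2-yl)propa-1,2-dien-1-yl}trimethylsilane | C[Si](C)(C)C(B1OC(C)(C)C(C)(C)O1)=[C@@]=C([H])c1cc(OCc2ccccc2)cc(OCc2ccccc2)c1
F8 | step 4 | (1R,2R)-2-[3,5-bis(benzyloxy)phenyl]-1-[4-(benzyloxy)-3-methoxyphenyl]-4-(trimethylsilyl)but-3-yn-1-ol | C[Si](C)(C)C#C[C@@H](c1cc(OCc2ccccc2)cc(OCc2ccccc2)c1)[C@@H](O)c1ccc(OCc2ccccc2)c(OC)c1
F9 | step 1 | racemic 1-[3,5-bis(benzyloxy)phenyl]prop-2-yn-1-ol | C#CC(O)c1cc(OCc2ccccc2)cc(OCc2ccccc2)c1
F10 | step 1 | (R)-1-[3,5-bis(benzyloxy)phenyl]prop-2-yn-1-yl acetate | C#C[C@H](c1cc(OCc2ccccc2)cc(OCc2ccccc2)c1)OC(C)=O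
F11 | step 1 | (S)-1-[3,5-bis(benzyloxy)phenyl]prop-2-yn-1-ol | C#C[C@@H](c1cc(OCc2ccccc2)cc(OCc2ccccc2)c1)O
A1 | alternative 1 | racemic 4-(benzyloxy)-6-bromo-2-[4-(benzyloxy)-3-methoxyphenyl]-1-benzofuran-3(2H)-one | O=C1C(c2ccc(OCc3ccccc3)c(OC)c2)Oc2cc(Br)cc(OCc3ccccc3)c12
A2 | alternative 1 | 3-(benzyloxy)-5-bromo-2-(trimethylsilyl)phenyl trifluoromethanesulfonate | C[Si](C)(C)c1c(OS(=O)(=O)C(F)(F)F)cc(Br)cc1OCc1ccccc1
A3 | alternative 1 | racemic methyl 2-[4-(benzyloxy)-3-methoxyphenyl]-2-hydroxyacetate | COC(=O)C(O)c1ccc(OCc2ccccc2)c(OC)c1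
A4 | alternative 2 | ethyl (2R,3R)-2-[4-(benzyloxy)-3-methoxyphenyl]-3-[3,5-bis(benzyloxy)phenyl]-4-oxo-2,3,4,5,6,7-hexahydro-1-benzofuran-6-carboxylate (C6 unassigned) | CCOC(=O)C1CC(=O)C2=C(C1)O[C@@H](c1ccc(OCc3ccccc3)c(OC)c1)[C@@H]2c1cc(OCc2ccccc2)cc(OCc2ccccc2)c1
A5 | alternative 2 | ethyl 3,5-dioxocyclohexane-1-carboxylate | CCOC(=O)C1CC(=O)CC(=O)C1
A6 | alternative 2 | (2R,5R)-1-[4-(benzyloxy)-3-methoxybenzyl]-2,5-dimethylthiolan-1-ium trifluoromethanesulfonate | C[C@@H]1CC[C@@H](C)[S+]1Cc1ccc(OCc2ccccc2)c(OC)c1.[O-]S(=O)(=O)C(F)(F)F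
A7 | alternative 3 | (2R,3R)-6-{(E)-2-[4-(benzyloxy)-3-methoxyphenyl]ethenyl}-3-[3,5-bis(benzyloxy)phenyl]-2-(4-hydroxy-3-methoxyphenyl)-2,3-dihydro-1-benzofuran-4-ol | COc1cc(/C=C/c2cc(O)c3c(c2)O[C@@H](c2ccc(O)c(OC)c2)[C@@H]3c2cc(OCc4ccccc4)cc(OCc4ccccc4)c2)ccc1OCc1ccccc1
A8 | alternative 3 | 2-{(1R)-1-[3,5-bis(benzyloxy)phenyl]-2-(4-hydroxy-3-methoxyphenyl)ethyl}-5-{(E)-2-[4-(benzyloxy)-3-methoxyphenyl]ethenyl}benzene-1,3-diol | COc1cc(C[C@H](c2cc(OCc3ccccc3)cc(OCc3ccccc3)c2)c2c(O)cc(/C=C/c3ccc(OCc4ccccc4)c(OC)c3)cc2O)ccc1O
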